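**Retrosynthetic overview**

- 24 ⇐ Steglich esterification and desilylation of 21 ⇐ Pd–formate hydrogenolysis of carbonate 20 (sets C9–H and C7=C8) ⇐ C9–C11 union of bicyclic enone 11 with chiral alkyllithium 18 (C11–C16, C13 from (R)-mevalonolactone).
- 11 ⇐ 8 (C2 acetyl turned into the C2 oxygen by Baeyer–Villiger oxidation with retention) ⇐ one-flask (3+3) annulation of 6-methylcarvone 2 with the C1–C2–C3 linchpin 6: C1–C10 by enolate SN2′ alkylation, then C3–C4 by iron-hydride hydrogen-atom transfer and 6-endo radical closure.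
- Enabling feature: in ring B the two fully substituted carbons C10 and C4 are 1,3-related across C5–H. In 2, C10 is the only enolisable carbon next to the C9 carbonyl and C4 is the internal carbon of the isopropenyl group on C5 (a latent tertiary radical), so a three-carbon allyl bromide/enone can bridge them.
- Ring order: ring B comes from (S)-carvone (C5 stereocenter, C7=C8–C9=O enone, C17 methyl); ring A is closed onto it in the key step; the side chain is attached last.

Key step: step 4

Remark: labdane numbering (C1–C20) is used for all ring carbons; 2 is carried on as its C10-epimer mixture (major epimer drawn) because C10 becomes planar again in step 4.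

**Route**

Step 1
Reactants: 1 (S)-(+)-carvone
Product: 2 (5S,6R)-2,6-dimethyl-5-(prop-1-en-2-yl)cyclohex-2-en-1-one (trans-6-methylcarvone, major epimer)
Conditions: LiN(iPr)2, THF, −78 °C; MeI, −78 → 0 °C
Reagents that add atoms: iodomethane, CI
Why: Kinetic deprotonation at the only α′-position (C10) and enolate alkylation should give 2, mainly with the methyl trans to the isopropenyl group; the C10 configuration does not matter because C10 is planarised again in step 4.

Step 2
Reactants: 3 but-3-en-2-one (methyl vinyl ketone); 4 formaldehyde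
Product: 5 3-(hydroxymethyl)but-3-en-2-one
Conditions: 37% aq. CH2O, DABCO (cat.), THF/H2O, 0 → 25 °C
Reagents that add atoms: none
Why: Morita–Baylis–Hillman reaction (amine adds to the enone, the zwitterionic enolate adds to formaldehyde, the amine is expelled); no stereocenter is formed.

Step 3
Reactants: 5 3-(hydroxymethyl)but-3-en-2-one
Product: 6 3-(bromomethyl)but-3-en-2-one
Conditions: PBr3, Et2O, −10 °C; used freshly prepared
Reagents that add atoms: phosphorus tribromide, BrP(Br)Br
Why: Bromination of a primary allylic alcohol with PBr3; SN2 and SN2′ pathways give the same compound because the allyl unit is symmetric, and no stereocenter is involved.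

Step 4
Reactants: 2 (5S,6R)-2,6-dimethyl-5-(prop-1-en-2-yl)cyclohex-2-en-1-one; 6 3-(bromomethyl)but-3-en-2-one
Product: 8 (4aR,7R,8aR)-7-acetyl-2,5,5,8a-tetramethyl-4a,5,6,7,8,8a-hexahydronaphthalen-1(4H)-one, via α-methylene ketone 7 (not isolated)
Conditions: LiN(iPr)2, THF, −78 °C; 6, −78 → −20 °C; then EtOH/(CH2OH)2, Fe(acac)3 (30 mol%), PhSiH3, 60 °C; then DBU (cat.), 25 °C
Reagents that add atoms: none
Why: The kinetic cross-conjugated lithium enolate of 2 attacks the CH2= terminus of 6 and expels bromide (SN2′ addition–elimination), forming C1–C10 and an α-methylene ketone in 7; PhSiH3 and Fe(acac)3 then transfer a hydrogen atom to the terminal carbon of the isopropenyl group, and the tertiary C4 radical adds to the enone CH2 (C3), forming C3–C4, before the α-keto radical at C2 is reduced and protonated. The closest known reaction types are the enolate allylation of 6-alkylcarvones with 2-(bromomethyl)acrylate-type electrophiles and the iron-mediated reductive olefin coupling (Giese-type radical conjugate addition) in its intramolecular form. Ring A closes in the 6-endo-trig mode, because 5-exo attack at the fully substituted C2 would join two quaternary carbons and is polarity-mismatched. C10 is set in the intermolecular step: in the enolate the isopropenyl group on C5 sits pseudo-axial (allylic 1,2-strain with the C10 methyl) and shields one face, so the C1 chain enters trans to it, which becomes the trans ring fusion on closure; C5 comes unchanged from carvone, C4 is not stereogenic, and the epimerisable C2 is equilibrated by DBU to the equatorial acetyl, anti to the axial methyls on C4 and C10. The step needs hydrogen-atom transfer to the 1,1-dialkyl alkene and not to the α-methylene ketone or the ring-B enone; the electron-neutral alkene is the usual donor under these conditions and its radical is trapped quickly by the tethered enone.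

Step 5
Reactants: 8 (4aR,7R,8aR)-7-acetyl-2,5,5,8a-tetramethyl-4a,5,6,7,8,8a-hexahydronaphthalen-1(4H)-one
Product: 10 (4aR,7R,8aR)-7-hydroxy-2,5,5,8a-tetramethyl-4a,5,6,7,8,8a-hexahydronaphthalen-1(4H)-one, via acetate 9 (not isolated)
Conditions: mCPBA, CH2Cl2, 0 → 25 °C; then MeOH, K2CO3, 25 °C
Reagents that add atoms: 3-chloroperoxybenzoic acid (mCPBA), OOC(=O)c1cccc(Cl)c1
Why: Baeyer–Villiger oxidation, in which the secondary ring carbon C2 migrates in preference to methyl with retention, so the equatorial acetyl should become the equatorial acetate while the hindered cross-conjugated C9 enone stays inert; methanolysis (transesterification) then frees the C2 alcohol.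

Step 6
Reactants: 10 (4aR,7R,8aR)-7-hydroxy-2,5,5,8a-tetramethyl-4a,5,6,7,8,8a-hexahydronaphthalen-1(4H)-one
Product: 11 (4aR,7R,8aR)-2,5,5,8a-tetramethyl-7-[(triethylsilyl)oxy]-4a,5,6,7,8,8a-hexahydronaphthalen-1(4H)-one
Conditions: Et3SiCl, imidazole, DMF, 25 °C
Reagents that add atoms: chlorotriethylsilane, CC[Si](Cl)(CC)CC
Why: Silyl ether formation at the unhindered equatorial secondary alcohol protects C2–OH against the organolithium and palladium steps.

Step 7
Reactants: 12 (R)-mevalonolactone
Product: 13 (S)-3-hydroxy-3-methyl-5-(phenylselanyl)pentanoic acid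
Conditions: (PhSe)2, NaBH4, EtOH/DMF, 25 → 120 °C; then aq. HCl
Reagents that add atoms: diphenyl diselenide, c1ccc(cc1)[Se][Se]c1ccccc1
Why: SN2 opening of the δ-lactone at C5 by the soft, weakly basic benzeneselenolate (alkyl–oxygen cleavage of a lactone) leaves the tertiary carbinol stereocenter untouched.

Step 8
Reactants: 13 (S)-3-hydroxy-3-methyl-5-(phenylselanyl)pentanoic acid
Product: 14 (S)-3-hydroxy-3-methylpent-4-enoic acid
Conditions: 30% H2O2, THF, 0 °C; then iPr2NH, 60 °C
Reagents that add atoms: none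
Why: Oxidation to the selenoxide and syn-elimination (selenoxide elimination) can only remove a hydrogen from C4 and should give the vinyl group; the stereocenter is not involved.

Step 9
Reactants: 14 (S)-3-hydroxy-3-methylpent-4-enoic acid
Product: 15 (S)-3-methylpent-4-ene-1,3-diol
Conditions: LiAlH4, THF, 0 → 65 °C
Reagents that add atoms: none
Why: Hydride reduction of the carboxylic acid to the primary alcohol; the stereocenter is not touched.

Step 10
Reactants: 15 (S)-3-methylpent-4-ene-1,3-diol
Product: 16 (S)-5-iodo-3-methylpent-1-en-3-ol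
Conditions: I2, PPh3, imidazole, CH2Cl2, 0 °C
Reagents that add atoms: iodine, II
Why: Appel-type iodination is selective for the primary over the tertiary allylic alcohol.

Step 11
Reactants: 16 (S)-5-iodo-3-methylpent-1-en-3-ol
Product: 17 triethyl{[(3S)-5-iodo-3-methylpent-1-en-3-yl]oxy}silane
Conditions: Et3SiOTf, 2,6-lutidine, CH2Cl2, −78 → 0 °C
Reagents that add atoms: triethylsilyl trifluoromethanesulfonate, CC[Si](CC)(CC)OS(=O)(=O)C(F)(F)F
Why: Silylation of the tertiary alcohol with a silyl triflate keeps the later C13 oxygen from being carbonated and ionised by palladium.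

Step 12
Reactants: 17 triethyl{[(3S)-5-iodo-3-methylpent-1-en-3-yl]oxy}silane; 11 (4aR,7R,8aR)-2,5,5,8a-tetramethyl-7-[(triethylsilyl)oxy]-4a,5,6,7,8,8a-hexahydronaphthalen-1(4H)-one
Product: 20 methyl (2R,5R,9R,10R,13S)-2,13-bis[(triethylsilyl)oxy]labda-7,14-dien-9-yl carbonate, via alkyllithium 18 (not isolated), via lithium alkoxide 19 (not isolated)
Conditions: 17, t-BuLi (2.1 equiv), Et2O/pentane, −78 °C; then 11, −78 → −40 °C; then ClCO2Me, −78 → 0 °C
Reagents that add atoms: methyl chloroformate, COC(Cl)=O
Why: Iodine–lithium exchange gives the primary alkyllithium 18 (kept cold in ether to suppress 1,4-silyl migration), which should add 1,2 to the C9 carbonyl from the face opposite the axial C10 methyl so that the new C9–O bond is syn to that methyl; the tertiary alkoxide 19 is then O-acylated to the allylic carbonate (organolithium 1,2-addition, then acylation).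

Step 13
Reactants: 20 methyl (2R,5R,9R,10R,13S)-2,13-bis[(triethylsilyl)oxy]labda-7,14-dien-9-yl carbonate
Product: 21 (2R,5R,9R,10R,13S)-2,13-bis[(triethylsilyl)oxy]labda-7,14-diene
Conditions: Pd(OAc)2 (5 mol%), PBu3 (20 mol%), HCO2H, Et3N, THF, 60 °C
Reagents that add atoms: none
Why: Palladium-catalysed formate hydrogenolysis of an allylic carbonate, in which zerovalent palladium ionises the C9–O bond with inversion and the hydride of the palladium formate is delivered on the palladium face to the more substituted allyl terminus C9; this should give the C7=C8 alkene and the C9 hydrogen anti to the C10 methyl (net inversion at C9).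

Step 14
Reactants: 21 (2R,5R,9R,10R,13S)-2,13-bis[(triethylsilyl)oxy]labda-7,14-diene
Product: 22 (2R,5R,9R,10R,13S)-labda-7,14-diene-2,13-diol
Conditions: Bu4NF, THF, 25 → 45 °C
Reagents that add atoms: none
Why: Fluoride-mediated desilylation should remove both triethylsilyl ethers without touching any stereocenter.

Step 15
Reactants: 22 (2R,5R,9R,10R,13S)-labda-7,14-diene-2,13-diol; 23 3-methylbut-2-enoic acid
Product: 24 (2R,5R,9R,10R,13S)-13-hydroxylabda-7,14-dien-2-yl 3-methylbut-2-enoate (target)
Conditions: DCC, DMAP (cat.), CH2Cl2, 0 → 25 °C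
Reagents that add atoms: none
Why: Steglich esterification should acylate the unhindered equatorial C2 alcohol and leave the tertiary C13 alcohol untouched; carbodiimide activation avoids the ketene pathway that deconjugates the enoate.

**Compound list**

1 | (S)-(+)-carvone | CC1=CC[C@@H](CC1=O)C(C)=C | starting material
2 | (5S,6R)-2,6-dimethyl-5-(prop-1-en-2-yl)cyclohex-2-en-1-one (major epimer) | O=C1C(C)=CC[C@H](C(C)=C)[C@H]1C | intermediate
3 | but-3-en-2-one | CC(=O)C=C | starting material
4 | formaldehyde | C=O | starting material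
5 | 3-(hydroxymethyl)but-3-en-2-one | CC(=O)C(=C)CO | intermediate
6 | 3-(bromomethyl)but-3-en-2-one | CC(=O)C(=C)CBr | intermediate
7 | (5R,6R)-2,6-dimethyl-6-(2-methylidene-3-oxobutyl)-5-(prop-1-en-2-yl)cyclohex-2-en-1-one | O=C1C(C)=CC[C@H](C(C)=C)[C@@]1(C)CC(=C)C(C)=O | intermediate
8 | (4aR,7R,8aR)-7-acetyl-2,5,5,8a-tetramethyl-4a,5,6,7,8,8a-hexahydronaphthalen-1(4H)-one | O=C1C(C)=CC[C@@H]2C(C)(C)C[C@@H](C(C)=O)C[C@@]12C | intermediate
9 | (4aR,7R,8aR)-7-acetoxy-2,5,5,8a-tetramethyl-4a,5,6,7,8,8a-hexahydronaphthalen-1(4H)-one | O=C1C(C)=CC[C@@H]2C(C)(C)C[C@@H](OC(C)=O)C[C@@]12C | intermediate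
10 | (4aR,7R,8aR)-7-hydroxy-2,5,5,8a-tetramethyl-4a,5,6,7,8,8a-hexahydronaphthalen-1(4H)-one | O=C1C(C)=CC[C@@H]2C(C)(C)C[C@@H](O)C[C@@]12C | intermediate
11 | (4aR,7R,8aR)-2,5,5,8a-tetramethyl-7-[(triethylsilyl)oxy]-4a,5,6,7,8,8a-hexahydronaphthalen-1(4H)-one | O=C1C(C)=CC[C@@H]2C(C)(C)C[C@@H](O[Si](CC)(CC)CC)C[C@@]12C | intermediate
12 | (R)-mevalonolactone | C[C@@]1(O)CCOC(=O)C1 | starting material
13 | (S)-3-hydroxy-3-methyl-5-(phenylselanyl)pentanoic acid | C[C@@](CC(=O)O)(O)CC[Se]c1ccccc1 | intermediate
14 | (S)-3-hydroxy-3-methylpent-4-enoic acid | C[C@@](CC(=O)O)(O)C=C | intermediate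
15 | (S)-3-methylpent-4-ene-1,3-diol | C[C@@](CCO)(O)C=C | intermediate
16 | (S)-5-iodo-3-methylpent-1-en-3-ol | C[C@@](CCI)(O)C=C | intermediate
17 | triethyl{[(3S)-5-iodo-3-methylpent-1-en-3-yl]oxy}silane | C[C@@](CCI)(O[Si](CC)(CC)CC)C=C | intermediate
18 | {(3S)-3-methyl-3-[(triethylsilyl)oxy]pent-4-en-1-yl}lithium | C[C@@](CC[Li])(O[Si](CC)(CC)CC)C=C | intermediate
19 | lithium (2R,5R,9R,10R,13S)-2,13-bis[(triethylsilyl)oxy]labda-7,14-dien-9-olate | C=C[C@@](C)(O[Si](CC)(CC)CC)CC[C@@]1(O[Li])C(C)=CC[C@@H]2C(C)(C)C[C@@H](O[Si](CC)(CC)CC)C[C@@]12C | intermediate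
20 | methyl (2R,5R,9R,10R,13S)-2,13-bis[(triethylsilyl)oxy]labda-7,14-dien-9-yl carbonate | C=C[C@@](C)(O[Si](CC)(CC)CC)CC[C@@]1(OC(=O)OC)C(C)=CC[C@@H]2C(C)(C)C[C@@H](O[Si](CC)(CC)CC)C[C@@]12C | intermediate
21 | (2R,5R,9R,10R,13S)-2,13-bis[(triethylsilyl)oxy]labda-7,14-diene | C=C[C@@](C)(O[Si](CC)(CC)CC)CC[C@@H]1C(C)=CC[C@@H]2C(C)(C)C[C@@H](O[Si](CC)(CC)CC)C[C@@]12C | intermediate
22 | (2R,5R,9R,10R,13S)-labda-7,14-diene-2,13-diol | C=C[C@@](C)(O)CC[C@@H]1C(C)=CC[C@@H]2C(C)(C)C[C@@H](O)C[C@@]12C | intermediate
23 | 3-methylbut-2-enoic acid | CC(C)=CC(=O)O | starting material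
24 | (2R,5R,9R,10R,13S)-13-hydroxylabda-7,14-dien-2-yl 3-methylbut-2-enoate | C=C[C@@](C)(O)CC[C@@H]1C(C)=CC[C@@H]2C(C)(C)C[C@@H](OC(=O)C=C(C)C)C[C@@]12C | target

**Step count and risks**

Total step count: 15. Longest linear sequence: 9 steps (steps 7–15, from 12); from 1 the sequence is 8 steps (1, 4, 5, 6, 12–15).

Steps most likely to fail:

Step 4. What may go wrong: hydrogen-atom transfer to the α-methylene ketone of 7 in place of the isopropenyl group (simple reduction, or ring closure with reversed regiochemistry), O-alkylation, or polymerisation of 6. Fallback, cationic in place of radical ring closure: it sets out from 2. Alkylation of the same enolate with 2,3-dichloropropene (LiN(iPr)2, THF/DMPU, NaI) should give (5R,6R)-6-(2-chloroprop-2-en-1-yl)-2,6-dimethyl-5-(prop-1-en-2-yl)cyclohex-2-en-1-one F1. Treatment with 90% H2SO4 at 0 °C (chloro-olefin annulation: the tertiary C4 cation from the isopropenyl group is trapped 6-endo by the vinyl chloride and the α-chloro cation is hydrolysed) should give (4aR,8aR)-2,5,5,8a-tetramethyl-4a,5,8,8a-tetrahydronaphthalene-1,7(4H,6H)-dione F2. Meerwein–Ponndorf–Verley reduction under equilibrating conditions (Al(OiPr)3, iPrOH, trace acetone, reflux) should reduce only the unhindered C2 ketone and settle on the equatorial alcohol, so the route is rejoined at 10.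

Step 12. What may go wrong: the neopentyl-type C9 ketone resists 1,2-addition, 18 undergoes 1,4-silyl migration from oxygen to carbon, or the hindered alkoxide is not acylated. Fallback, cross-coupling in place of carbonyl addition: it sets out from 11. KN(SiMe3)2 and PhNTf2 (the only enolisation mode is γ-deprotonation at C6) should give (4aR,7R,8aR)-2,5,5,8a-tetramethyl-7-[(triethylsilyl)oxy]-4a,5,6,7,8,8a-hexahydronaphthalen-1-yl trifluoromethanesulfonate F3. Negishi coupling with {(3S)-3-methyl-3-[(triethylsilyl)oxy]pent-4-en-1-yl}zinc iodide F4 (from 17, Zn, LiCl, THF; Pd(PPh3)4) should give (2R,5R,10R,13S)-2,13-bis[(triethylsilyl)oxy]labda-6,8,14-triene F5. 1,4-Hydrogenation of the s-cis ring diene with (η6-methyl benzoate)Cr(CO)3 and H2 (cis-1,4 addition from the face opposite the C10 methyl; the isolated vinyl group is not reduced) should then lead directly to 21.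

Step 13. What may go wrong: hydride delivery to C7 giving the tetrasubstituted C8=C9 alkene, β-hydride elimination to dienes, or poor facial control at C9 if the addition in step 12 was not face-selective. Fallback, reduction with thermodynamic control at C9: it sets out from alkoxide 19, which is quenched with aqueous NH4Cl in place of methyl chloroformate to give (2R,5R,9R,10R,13S)-2,13-bis[(triethylsilyl)oxy]labda-7,14-dien-9-ol F6. Oxidative 1,3-transposition with pyridinium chlorochromate ([C5H5NH][CrO3Cl], CH2Cl2) should give (2R,5R,10R,13S)-2,13-bis[(triethylsilyl)oxy]labda-8,14-dien-7-one F7. Li/NH3 reduction (axial protonation at C9 anti to the C10 methyl, independent of the earlier addition face) with trapping of the regiodefined enolate by PhNTf2 should give (2R,5R,9S,10R,13S)-2,13-bis[(triethylsilyl)oxy]labda-7,14-dien-7-yl trifluoromethanesulfonate F8. Reduction of the triflate with Pd(OAc)2, PPh3, HCO2H and Bu3N in DMF should return the route at 21.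

Further compounds
F1 | step 4 | (5R,6R)-6-(2-chloroprop-2-en-1-yl)-2,6-dimethyl-5-(prop-1-en-2-yl)cyclohex-2-en-1-one | O=C1C(C)=CC[C@H](C(C)=C)[C@@]1(C)CC(Cl)=C
F2 | step 4 | (4aR,8aR)-2,5,5,8a-tetramethyl-4a,5,8,8a-tetrahydronaphthalene-1,7(4H,6H)-dione | O=C1C(C)=CC[C@@H]2C(C)(C)CC(=O)C[C@@]12C
F3 | step 12 | (4aR,7R,8aR)-2,5,5,8a-tetramethyl-7-[(triethylsilyl)oxy]-4a,5,6,7,8,8a-hexahydronaphthalen-1-yl trifluoromethanesulfonate | O=S(=O)(OC1=C(C)C=C[C@@H]2C(C)(C)C[C@@H](O[Si](CC)(CC)CC)C[C@@]12C)C(F)(F)F
F4 | step 12 | {(3S)-3-methyl-3-[(triethylsilyl)oxy]pent-4-en-1-yl}zinc iodide | C[C@@](CC[Zn]I)(O[Si](CC)(CC)CC)C=C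
F5 | step 12 | (2R,5R,10R,13S)-2,13-bis[(triethylsilyl)oxy]labda-6,8,14-triene | C=C[C@@](C)(O[Si](CC)(CC)CC)CCC1=C(C)C=C[C@@H]2C(C)(C)C[C@@H](O[Si](CC)(CC)CC)C[C@@]12C
F6 | step 13 | (2R,5R,9R,10R,13S)-2,13-bis[(triethylsilyl)oxy]labda-7,14-dien-9-ol | C=C[C@@](C)(O[Si](CC)(CC)CC)CC[C@@]1(O)C(C)=CC[C@@H]2C(C)(C)C[C@@H](O[Si](CC)(CC)CC)C[C@@]12C
F7 | step 13 | (2R,5R,10R,13S)-2,13-bis[(triethylsilyl)oxy]labda-8,14-dien-7-one | C=C[C@@](C)(O[Si](CC)(CC)CC)CCC1=C(C)C(=O)C[C@@H]2C(C)(C)C[C@@H](O[Si](CC)(CC)CC)C[C@@]12C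
F8 | step 13 | (2R,5R,9S,10R,13S)-2,13-bis[(triethylsilyl)oxy]labda-7,14-dien-7-yl trifluoromethanesulfonate | C=C[C@@](C)(O[Si](CC)(CC)CC)CC[C@@H]1C(C)=C(OS(=O)(=O)C(F)(F)F)C[C@@H]2C(C)(C)C[C@@H](O[Si](CC)(CC)CC)C[C@@]12C
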